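The numbers in the tables come from a simulation with constants of no real substance; the scatter is artificial.

How much ring can the flask hold at its best, when ring is also lost again?

| flask | starting material | activator | remark | time |
|---|---|---|---|---|
| Thursday's | 0.75 M | 1.2 equiv | run made earlier |  |
| Saturday's | 1.5 M | 0.60 equiv | run made earlier |  |
| flask | 1.5 M | 1.20 equiv |  | 3.0 h |

| run | time / h | ring / % | starting material / % |
|---|---|---|---|
| Thursday's | 0.0417 | 6.2 | 26.7 |
| Thursday's | 0.200 | 16.6 | 3.5 |
| Thursday's | 0.833 | 4.2 | 0 |
| Thursday's | 4.00 | 0.9 | 0.5 |
| Saturday's | 0.0417 | 4.2 | 45.4 |
| Saturday's | 0.200 | 10.2 | 36.1 |
| Saturday's | 0.833 | 1.5 | 35.1 |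
| Saturday's | 4.00 | 0.9 | 34.2 |

(standard deviation of a reading: 0.5 percentage points)

- the best time, 3.0 h at the latest, for ring
- the amount of ring, in percent of the starting material charged, at that time
- the first time at which ring reaches 8.6 %, in the same percent, in min

- percent here means starting material units held: one open dimer counts as two
- the numbers in the tables scatter by 0.5 percentage points (one standard deviation)
- steps that have been proposed: starting material + activator -> activated form; activated form <-> ring; starting material + activated form -> open dimer; activated form -> side product; activated form -> decomposed reagent

Both runs can be read through one number, the peak yield F: ring near its top per unit of activated form made, the amount made being capped by the smaller charge. Thursday's starting material is down to 3.5 % at 0.200 h. Saturday's stays near 34.2 %, with activator the limiting reagent at 0.60 equiv. Saturday's reading gives F = 17.0 % of the amount made, and Thursday's, counted on the starting material consumed, gives 17.2 %.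

The flask, at 1.20 equiv, has activator for its whole charge, and a reading need not catch the top, so F, itself a reading with its scatter, serves as an estimated lower edge for the flask's top. The charge caps ring at 100 %, which is loose. Thursday's fall from 16.6 % to 4.2 %, run back as an exponential to 0.0417 h, a time at which ring in both runs stood below its reading at 0.200 h, gives a tighter upper edge, an estimate, of 23.4 %. This reckoning commits to the lower edge.

The forecast, inside the bracket, gives 18 % at 0.14 h and the asked level at 2.6 min, on the ground that “Ring yield scales with activated form”. The flask gives 17.2 % at 0.173 h, and the asked level at 2.85 min.

    starting material + activator → activated form (k = 0.980 L mol⁻¹ min⁻¹)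
    activated form ⇌ ring (K = 0.840, k = 0.0620 min⁻¹)
    starting material + activated form → open dimer (k = 0.0230 L mol⁻¹ min⁻¹)
    activated form → side product (k = 0.0520 min⁻¹)
    activated form → decomposed reagent (k = 0.0860 min⁻¹)

In the flask, starting material's half-life by activation alone, the other concentrations as charged, is 0.39 min, far shorter than activated form's 0.19 h by the forward closure alone, and at 0.173 h the flask holds 0.614 % starting material beside 20.4 % activated form and 17.2 % ring. With 0.720 equiv of activator, the same flask is capped by activator and F gives 12.2 %; computed, its top is 12.2 %, and at 3.00 h it holds 23 % of the starting material and 0 % of the activator.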